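**Plan**

1. Disconnections: first the C(sp)–C(sp2) bond between the ring alkyne and the (E)-alkene (Sonogashira), giving oxolane alkyne 11 and bromo-iodo-triene 20; then 20 at its inner (Z)-alkene (Wittig); last the oxolane at C3–C4 and O1–C5 (ring numbering: O1, C2 with the ester chain, C3, C4, C5 with the alkyne).
2. Enabling feature: C5 is both propargylic and bonded to the ring oxygen, so the C4–C5 edge is the alkene of a 1,3-enyne, and O1–C2–C3 is a terminal epoxide opened at its CH2 group. A radical at C3 and the hydroxyl group at C2 can therefore add across the enyne alkene as one [3+2] unit.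
3. Forward: (R)-epoxide 3 → iodohydrin 4; copper-catalysed radical [3+2] annulation of 4 with silyl enyne 7 builds the oxolane in one operation; desilylation; side chain 20 (four steps, made separately) is joined last.
4. Stereochemistry: C2 from hydrolytic kinetic resolution; C5 in the annulation (chair-like alkoxy-copper ring plus chiral ligand, trans); (E)-alkene from hydrozirconation–iodination; (Z,Z)-bromodiene from a (Z)-bromoacrylate and a Z-selective Wittig reaction.

Key step: step 5

The enantiomer of the bisoxazoline ligand in step 5 is chosen to be the one whose facial preference matches the substrate-based chair preference.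

**Step 1**
Reactants: 1 methyl hex-5-enoate
Product: 2 methyl 4-(oxiran-2-yl)butanoate (racemic)
Conditions: mCPBA (1.2 equiv), NaHCO3, CH2Cl2, 0 °C to rt
Reagents that add atoms: mCPBA (3-chloroperoxybenzoic acid), OOC(=O)c1cccc(Cl)c1
Why: Prilezhaev epoxidation of the isolated terminal alkene by the peracid; the ester is inert and the product is racemic by design.

**Step 2**
Reactants: 2 methyl 4-(oxiran-2-yl)butanoate (racemic)
Product: 3 methyl 4-[(2R)-oxiran-2-yl]butanoate
Conditions: (R,R)-(salen)Co(OAc) (0.5 mol %; salen = N,N'-bis(3,5-di-tert-butylsalicylidene)cyclohexane-1,2-diamine dianion, trivalent cobalt), H2O (0.55 equiv), THF (minimal), 0 °C to rt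
Reagents that add atoms: none
Why: Jacobsen hydrolytic kinetic resolution: the (R,R) complex should hydrolyse the (S)-epoxide selectively, as with other alkyl-substituted terminal epoxides, and leave the (R)-epoxide, which becomes C2 of the oxolane.

**Step 3**
Reactants: 3 methyl 4-[(2R)-oxiran-2-yl]butanoate
Product: 4 methyl (5R)-5-hydroxy-6-iodohexanoate
Conditions: LiI (1.5 equiv), AcOH (1.5 equiv), THF, rt; used at once
Reagents that add atoms: lithium iodide, [Li+].[I-]
Why: Regioselective SN2 opening of the terminal epoxide by iodide at the CH2 carbon (halohydrin formation) leaves the stereocentre untouched; immediate use forestalls reclosure and δ-lactonisation.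

**Step 4**
Reactants: 5 bromoethene (vinyl bromide, 1.0 M in THF); 6 ethynyltri(propan-2-yl)silane
Product: 7 (but-3-en-1-yn-1-yl)tri(propan-2-yl)silane
Conditions: Pd(PPh3)2Cl2 (2 mol %), CuI (4 mol %), iPr2NH, THF, rt, sealed flask
Reagents that add atoms: none
Why: Sonogashira coupling of a vinyl bromide with a terminal alkyne; no stereocentre is formed, and the bulky silyl group makes the enyne easy to handle and shields the alkyne terminus in step 5.

**Step 5**
Reactants: 4 methyl (5R)-5-hydroxy-6-iodohexanoate; 7 (but-3-en-1-yn-1-yl)tri(propan-2-yl)silane (3 equiv)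
Product: 10 methyl 4-[(2R,5S)-5-{[tri(propan-2-yl)silyl]ethynyl}oxolan-2-yl]butanoate, via primary β-hydroxyalkyl radical 8 (not isolated), via propargylic radical 9 (not isolated)
Conditions: Cu(MeCN)4PF6 (10 mol %), tBu-box (12 mol %, as the matched enantiomer), iPr2NEt (3 equiv), PhCMe2OOSiMe3 (2.5 equiv, slow addition), MeCN, 0 °C to rt
Reagents that add atoms: none
Why: Proposed new method: monovalent copper cleaves the silyl peroxide to a divalent copper silanolate and a cumyloxyl radical, this abstracts an α-hydrogen from iPr2NEt, the α-aminoalkyl radical takes the iodine atom from 4 (halogen-atom transfer), the primary radical 8 adds to the CH2 terminus of 7 (C3–C4 bond), and the propargylic radical 9 is captured by divalent copper that already holds the C2 alkoxide, whereupon C–O reductive elimination from trivalent copper forms the O1–C5 bond and returns monovalent copper. The closest known reaction types are the copper-catalysed coupling of unactivated alkyl iodides with nitrogen nucleophiles by halogen-atom transfer to α-aminoalkyl radicals and the copper-catalysed radical 1,2-difunctionalisation of 1,3-enynes; what is new is that radical and nucleophile sit in one three-atom unit, so that the relay becomes a [3+2] annulation. The oxolane closes by reductive elimination from a six-membered alkoxy(alkyl)copper ring, formally a 5-exo-tet closure at C5. C5 is set in this copper ring: capture of the planar radical should be reversible, the chair that places the ester chain at C2 and the alkynyl group at C5 both equatorial should be preferred, and elimination with retention at carbon turns it into the 2,5-trans oxolane, a preference that the tBu-box ligand is meant to reinforce, while C2 is carried over from 4. The step needs attack at the alkene terminus and 1,2- instead of 1,4-capture; the unsubstituted vinyl group and the propargylic stabilisation of 9 secure the first, the bulky silyl group and the strain of a seven-membered cyclic allene the second. A propargylic iodide formed by iodine transfer would not be lost, since monovalent copper should return it to 9, so that both C5 epimers drain into the same copper ring.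

**Step 6**
Reactants: 10 methyl 4-[(2R,5S)-5-{[tri(propan-2-yl)silyl]ethynyl}oxolan-2-yl]butanoate
Product: 11 methyl 4-[(2R,5S)-5-ethynyloxolan-2-yl]butanoate
Conditions: Bu4NF (1.2 equiv), AcOH (1.2 equiv), THF, 0 °C to rt
Reagents that add atoms: none
Why: Fluoride-induced protodesilylation of the alkynylsilane; buffered fluoride spares the methyl ester, and neither stereocentre is acidic enough to epimerise.

**Step 7**
Reactants: 12 hept-6-yn-1-ol
Product: 13 7-bromohept-1-yne
Conditions: CBr4 (1.2 equiv), PPh3 (1.25 equiv), CH2Cl2, 0 °C to rt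
Reagents that add atoms: carbon tetrabromide, BrC(Br)(Br)Br
Why: Appel bromination of the primary alcohol by SN2 displacement of the oxyphosphonium group; the terminal alkyne is inert.

**Step 8**
Reactants: 13 7-bromohept-1-yne
Product: 15 (1E)-7-bromo-1-iodohept-1-ene, via (E)-alkenylzirconocene chloride 14 (not isolated)
Conditions: Cp2Zr(H)Cl (1.2 equiv), CH2Cl2, rt, dark; then I2 (1.2 equiv), 0 °C
Reagents that add atoms: iodine, II
Why: Hydrozirconation adds Zr–H syn to the terminal alkyne with zirconium at the terminus, and iodinolysis with retention gives the (E)-vinyl iodide; the primary bromide is tolerated by Cp2Zr(H)Cl.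

**Step 9**
Reactants: 15 (1E)-7-bromo-1-iodohept-1-ene
Product: 16 [(6E)-7-iodohept-6-en-1-yl]triphenylphosphonium bromide
Conditions: PPh3 (1.1 equiv), MeCN, 80 °C, dark
Reagents that add atoms: triphenylphosphine, c1ccc(cc1)P(c1ccccc1)c1ccccc1
Why: SN2 quaternisation of the phosphine by the primary alkyl bromide; the vinyl iodide does not react with the phosphine in the absence of a transition metal.

**Step 10**
Reactants: 16 [(6E)-7-iodohept-6-en-1-yl]triphenylphosphonium bromide; 17 ethyl (2Z)-3-bromoprop-2-enoate
Product: 20 (1Z,3Z,9E)-1-bromo-10-iododeca-1,3,9-triene, via phosphonium ylide 18 (not isolated), via (Z)-3-bromoprop-2-enal 19 (not isolated)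
Conditions: 17, iBu2AlH (1.0 equiv), CH2Cl2, −78 °C; separately 16, NaN(SiMe3)2 (1.0 equiv), THF, −78 to 0 °C; ylide solution added to the aldehyde at −78 °C, then to rt
Reagents that add atoms: none
Why: Wittig olefination of a non-stabilised ylide under lithium-free conditions should give the new C=C bond with Z geometry by kinetic control through the cis-oxaphosphetane; the aldehyde is released from its aluminium hemiacetal at low temperature and carries its Z C=C bond over from 17.

**Step 11**
Reactants: 11 methyl 4-[(2R,5S)-5-ethynyloxolan-2-yl]butanoate; 20 (1Z,3Z,9E)-1-bromo-10-iododeca-1,3,9-triene (1.2 equiv)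
Product: 21 methyl 4-[(2R,5S)-5-[(3E,9Z,11Z)-12-bromododeca-3,9,11-trien-1-yn-1-yl]oxolan-2-yl]butanoate
Conditions: Pd(PPh3)4 (5 mol %), CuI (10 mol %), iPr2NH, THF, 0 °C, dark
Reagents that add atoms: none
Why: Sonogashira coupling; oxidative addition of zerovalent palladium to the C–I bond is much faster than to the C–Br bond of the dienyl bromide at 0 °C, the alkene geometries are retained and no stereocentre is touched.

**Compound list**

1 | methyl hex-5-enoate | COC(=O)CCCC=C | starting material
2 | methyl 4-(oxiran-2-yl)butanoate (racemic) | COC(=O)CCCC1CO1 | intermediate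
3 | methyl 4-[(2R)-oxiran-2-yl]butanoate | COC(=O)CCC[C@@H]1CO1 | intermediate
4 | methyl (5R)-5-hydroxy-6-iodohexanoate | COC(=O)CCC[C@@H](O)CI | intermediate
5 | bromoethene (vinyl bromide) | C=CBr | starting material
6 | ethynyltri(propan-2-yl)silane | C#C[Si](C(C)C)(C(C)C)C(C)C | starting material
7 | (but-3-en-1-yn-1-yl)tri(propan-2-yl)silane | C=CC#C[Si](C(C)C)(C(C)C)C(C)C | intermediate
8 | 2-hydroxy-6-methoxy-6-oxohexyl radical, carbinol carbon configured as in 4 (not isolated) | COC(=O)CCC[C@@H](O)[CH2] | intermediate
9 | 6-hydroxy-10-methoxy-10-oxo-1-[tri(propan-2-yl)silyl]dec-1-yn-3-yl radical, carbinol carbon configured as in 4 (not isolated) | COC(=O)CCC[C@@H](O)CC[CH]C#C[Si](C(C)C)(C(C)C)C(C)C | intermediate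
10 | methyl 4-[(2R,5S)-5-{[tri(propan-2-yl)silyl]ethynyl}oxolan-2-yl]butanoate | COC(=O)CCC[C@@H]1CC[C@@H](C#C[Si](C(C)C)(C(C)C)C(C)C)O1 | intermediate
11 | methyl 4-[(2R,5S)-5-ethynyloxolan-2-yl]butanoate | COC(=O)CCC[C@@H]1CC[C@@H](C#C)O1 | intermediate
12 | hept-6-yn-1-ol | OCCCCCC#C | starting material
13 | 7-bromohept-1-yne | BrCCCCCC#C | intermediate
14 | [(1E)-7-bromohept-1-en-1-yl]chloridobis(cyclopentadienyl)zirconium, rings drawn σ-bonded (not isolated) | BrCCCCC/C=C/[Zr](Cl)(C1C=CC=C1)C1C=CC=C1 | intermediate
15 | (1E)-7-bromo-1-iodohept-1-ene | BrCCCCC/C=C/I | intermediate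
16 | [(6E)-7-iodohept-6-en-1-yl]triphenylphosphonium bromide | I/C=C/CCCCC[P+](c1ccccc1)(c1ccccc1)c1ccccc1.[Br-] | intermediate
17 | ethyl (2Z)-3-bromoprop-2-enoate | CCOC(=O)/C=C\Br | starting material
18 | [(6E)-7-iodohept-6-en-1-ylidene]triphenyl-λ5-phosphane (not isolated) | I/C=C/CCCCC=P(c1ccccc1)(c1ccccc1)c1ccccc1 | intermediate
19 | (2Z)-3-bromoprop-2-enal (not isolated) | O=C/C=C\Br | intermediate
20 | (1Z,3Z,9E)-1-bromo-10-iododeca-1,3,9-triene | I/C=C/CCCC/C=C\C=C/Br | intermediate
21 | methyl 4-[(2R,5S)-5-[(3E,9Z,11Z)-12-bromododeca-3,9,11-trien-1-yn-1-yl]oxolan-2-yl]butanoate | COC(=O)CCC[C@@H]1CC[C@@H](C#C/C=C/CCCC/C=C\C=C/Br)O1 | target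

**Step count and risks**

Total steps: 11. Longest linear sequence: 6 (steps 1, 2, 3, 5, 6, 11).

Steps most likely to fail:

1. Step 5 (proposed new method). What may go wrong: reclosure of the iodohydrin to the epoxide or δ-lactonisation before halogen-atom transfer; interception of the primary radical by copper before it adds to the enyne; outer-sphere oxidation of the propargylic radical to a free cation, which would close the ring with poor facial selectivity at C5. Fallback, setting out from 4 and coming back at 11: radical allylation of 4 (allyltributylstannane, AIBN, benzene, 80 °C; Keck allylation) would give methyl (5R)-5-hydroxynon-8-enoate F1. Aerobic oxidative cyclisation of F1 with Co(modp)2 (modp = 1-morpholinocarbamoyl-4,4-dimethylpentane-1,3-dionate, divalent cobalt; O2, tBuOOH, iPrOH, 55 °C; Mukaiyama type), a reaction known to close 1-substituted pent-4-en-1-ols to 2,5-trans oxolanes, would give methyl 4-[(2R,5S)-5-(hydroxymethyl)oxolan-2-yl]butanoate F2. Dess–Martin oxidation would give methyl 4-[(2R,5S)-5-formyloxolan-2-yl]butanoate F3, and Seyferth–Gilbert homologation with dimethyl (1-diazo-2-oxopropyl)phosphonate (K2CO3, MeOH, 0 °C to rt) would give 11. Here the ring arises by C–O closure alone and C5 is set by the cobalt-mediated cyclisation.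

2. Step 10. What may go wrong: isomerisation of the (Z)-bromo-enal to the E form before it is consumed, and loss of Z selectivity in the olefination caused by the aluminium salts that accompany the aldehyde. Fallback, setting out from 16 and coming back at 20: the ylide 18 (from 16, NaN(SiMe3)2, THF, −78 °C) would be combined with commercial 3-(trimethylsilyl)prop-2-ynal to give [(3Z,9E)-10-iododeca-3,9-dien-1-yn-1-yl]trimethylsilane F4. Bromodesilylation (N-bromosuccinimide, AgNO3 cat., acetone) would give (3Z,9E)-1-bromo-10-iododeca-3,9-dien-1-yne F5. Syn reduction of the bromoalkyne with diimide (2-nitrobenzenesulfonohydrazide, Et3N, THF/iPrOH, rt) would give 20; the terminal Z geometry then comes from syn hydrogen delivery to an alkyne and not from a preformed (Z)-enal.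

3. Step 11. What may go wrong: competing oxidative addition at the dienyl C–Br bond (oligomeric enynes) and palladium-induced isomerisation of the (Z,Z)-bromodiene. Fallback, setting out from 11 and 15 and coming back at 21: Sonogashira coupling of 11 with 15 (Pd(PPh3)4, CuI, iPr2NH, THF, rt; the alkyl bromide is inert) would give methyl 4-[(2R,5S)-5-[(3E)-9-bromonon-3-en-1-yn-1-yl]oxolan-2-yl]butanoate F6. Quaternisation (PPh3, MeCN, 80 °C) would give {(6E)-9-[(2S,5R)-5-(4-methoxy-4-oxobutyl)oxolan-2-yl]non-6-en-8-yn-1-yl}triphenylphosphonium bromide F7. Deprotonation (NaN(SiMe3)2, THF, −78 °C) would give the corresponding ylide F8, and Wittig reaction with 19 (made from 17 as in step 10) would give 21, so that the bromodiene never meets palladium.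

**Further compounds**

F1 | step 5 | methyl (5R)-5-hydroxynon-8-enoate | COC(=O)CCC[C@@H](O)CCC=C
F2 | step 5 | methyl 4-[(2R,5S)-5-(hydroxymethyl)oxolan-2-yl]butanoate | COC(=O)CCC[C@@H]1CC[C@@H](CO)O1
F3 | step 5 | methyl 4-[(2R,5S)-5-formyloxolan-2-yl]butanoate | COC(=O)CCC[C@@H]1CC[C@@H](C=O)O1
F4 | step 10 | [(3Z,9E)-10-iododeca-3,9-dien-1-yn-1-yl]trimethylsilane | I/C=C/CCCC/C=C\C#C[Si](C)(C)C
F5 | step 10 | (3Z,9E)-1-bromo-10-iododeca-3,9-dien-1-yne | I/C=C/CCCC/C=C\C#CBr
F6 | step 11 | methyl 4-[(2R,5S)-5-[(3E)-9-bromonon-3-en-1-yn-1-yl]oxolan-2-yl]butanoate | COC(=O)CCC[C@@H]1CC[C@@H](C#C/C=C/CCCCCBr)O1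
F7 | step 11 | {(6E)-9-[(2S,5R)-5-(4-methoxy-4-oxobutyl)oxolan-2-yl]non-6-en-8-yn-1-yl}triphenylphosphonium bromide | COC(=O)CCC[C@@H]1CC[C@@H](C#C/C=C/CCCCC[P+](c2ccccc2)(c2ccccc2)c2ccccc2)O1.[Br-]
F8 | step 11 | {(6E)-9-[(2S,5R)-5-(4-methoxy-4-oxobutyl)oxolan-2-yl]non-6-en-8-yn-1-ylidene}triphenyl-λ5-phosphane | COC(=O)CCC[C@@H]1CC[C@@H](C#C/C=C/CCCCC=P(c2ccccc2)(c2ccccc2)c2ccccc2)O1
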